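The seven-membered ring is cut into C6–C7–C8, a (Z)-β-silylacryloylsilane, and C9–C10–C1–C5, the enolate of a cyclopentenyl methyl ketone (C1 methyl-bearing ring-fusion carbon, C2–C4 five-membered ring, C5 ring-fusion CH, C6–C10 seven-membered ring; C6 aroyloxy, C8/C9 oxirane, C10 carbinol). One Brook-rearrangement-mediated (3+4) annulation (carbonyl addition, silyl shift, cyclopropanolate, anionic oxy-Cope) joins C8 to C9 and C6 to C5, sets C5 and C6, and leaves a C10 enolate that is methylated at C1 in the same flask. It exploits the oxygenated carbons C8 and C10 flanking C9 and the ring-fusion pair C1/C5. The trans-fused oxirane follows from the E cycloheptene.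

Key step: step 9

Remark on the chemistry: read literally, the descriptors (8R,9R) place C7 and C10 on opposite sides of the oxirane, so the oxirane is trans-fused to the seven-membered ring (oxygen β at C8, α at C9); the end game therefore epoxidises the E isomer of the C8=C9 cycloheptene, because the Z alkene could only give a cis-fused oxirane.

Convention: all bicyclic compounds are trans-fused bicyclo[5.3.0]decanes numbered as above (C10 bonded to C1); β is the face of the C1 methyl group, α the opposite face.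

Step 1
Reactants: 1 cyclopent-4-ene-1,3-dione
Product: 2 1,4-dioxaspiro[4.4]non-8-en-7-one
Conditions: 1,2-bis(trimethylsilyloxy)ethane (1.0 equiv), TMSOTf (cat.), CH2Cl2, -78 °C
Reagents that add atoms: 1,2-bis(trimethylsilyloxy)ethane, C[Si](C)(C)OCCO[Si](C)(C)C
Why: Silyl-transfer ketalisation of one carbonyl group of the symmetrical dione; the remaining carbonyl is then part of a less electrophilic enone, so the reaction should stop at the mono-ketal.

Step 2
Reactants: 2 1,4-dioxaspiro[4.4]non-8-en-7-one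
Product: 3 8-iodo-1,4-dioxaspiro[4.4]non-8-en-7-one
Conditions: I2, pyridine, CH2Cl2, 0 °C to rt
Reagents that add atoms: iodine, II
Why: α-Iodination of a cyclic enone by conjugate addition of pyridine, iodination of the enolate and elimination.

Step 3
Reactants: 3 8-iodo-1,4-dioxaspiro[4.4]non-8-en-7-one
Product: 4 (7R)-8-iodo-1,4-dioxaspiro[4.4]non-8-en-7-ol
Conditions: (S)-2-methyl-CBS-oxazaborolidine (0.2 equiv), BH3·SMe2, THF, -20 °C; MeOH quench
Reagents that add atoms: none
Why: Corey–Bakshi–Shibata reduction of an α-iodo enone, in which the iodoalkenyl side acts as the large group, so the (S)-catalyst should give the (R)-carbinol (the later C2, oxygen α).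

Step 4
Reactants: 4 (7R)-8-iodo-1,4-dioxaspiro[4.4]non-8-en-7-ol
Product: 5 tert-butyl{[(7R)-8-iodo-1,4-dioxaspiro[4.4]non-8-en-7-yl]oxy}dimethylsilane
Conditions: TBSCl, imidazole, DMF, rt
Reagents that add atoms: tert-butyldimethylsilyl chloride, CC(C)(C)[Si](C)(C)Cl
Why: Standard silylation of a secondary allylic alcohol; the bulky silyl ether later serves as the steric director on the α face.

Step 5
Reactants: 5 tert-butyl{[(7R)-8-iodo-1,4-dioxaspiro[4.4]non-8-en-7-yl]oxy}dimethylsilane
Product: 6 1-[(7R)-7-(tert-butyldimethylsilyloxy)-1,4-dioxaspiro[4.4]non-8-en-8-yl]ethan-1-one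
Conditions: t-BuLi (2.1 equiv), Et2O, -78 °C; then N-methoxy-N-methylacetamide, -78 to 0 °C
Reagents that add atoms: N-methoxy-N-methylacetamide, CC(=O)N(C)OC
Why: Iodine–lithium exchange and acylation of the vinyllithium with a Weinreb amide, which stops at the ketone through the chelated tetrahedral adduct.

Step 6
Reactants: 7 tert-butyldimethyl(prop-2-yn-1-yloxy)silane
Product: 9 1-(tert-butyldimethylsilyl)-3-(dimethylphenylsilyl)prop-2-yn-1-ol, via bis-silyl propargyl ether 8 (not isolated)
Conditions: n-BuLi, THF, -78 °C; PhMe2SiCl, -78 to 0 °C; then t-BuLi, -78 to -40 °C; AcOH quench at -78 °C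
Reagents that add atoms: chloro(dimethyl)phenylsilane, C[Si](C)(Cl)c1ccccc1
Why: C-Silylation of the lithium acetylide, then propargylic deprotonation triggers a [1,2]-retro-Brook shift of the tert-butyldimethylsilyl group from oxygen to carbon (the new stereocentre is racemic and is removed in step 8).

Step 7
Reactants: 9 1-(tert-butyldimethylsilyl)-3-(dimethylphenylsilyl)prop-2-yn-1-ol
Product: 10 (2Z)-1-(tert-butyldimethylsilyl)-3-(dimethylphenylsilyl)prop-2-en-1-ol
Conditions: H2 (1 atm), Pd/CaCO3 poisoned with Pb(OAc)2, quinoline, hexane/EtOAc, rt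
Reagents that add atoms: none
Why: Syn semihydrogenation of the silylalkyne on the poisoned palladium surface sets the Z vinylsilane.

Step 8
Reactants: 10 (2Z)-1-(tert-butyldimethylsilyl)-3-(dimethylphenylsilyl)prop-2-en-1-ol
Product: 11 (2Z)-1-(tert-butyldimethylsilyl)-3-(dimethylphenylsilyl)prop-2-en-1-one
Conditions: Dess–Martin periodinane, NaHCO3, CH2Cl2, 0 °C, light excluded
Reagents that add atoms: none
Why: Dess–Martin oxidation of the α-silyl carbinol to the acylsilane under neutral conditions that should avoid Brook rearrangement and Z to E isomerisation.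

Step 9
Reactants: 6 1-[(7R)-7-(tert-butyldimethylsilyloxy)-1,4-dioxaspiro[4.4]non-8-en-8-yl]ethan-1-one; 11 (2Z)-1-(tert-butyldimethylsilyl)-3-(dimethylphenylsilyl)prop-2-en-1-one
Product: 15 2α,8-bis(tert-butyldimethylsilyloxy)-6α-(dimethylphenylsilyl)-4,4-ethylenedioxy-1β-methylbicyclo[5.3.0]dec-7-en-10-one, via lithium dienolate 12 (not isolated), via divinylcyclopropanolate 13 (not isolated), via bicyclic lithium enolate 14 (not isolated)
Conditions: LDA, THF, -80 °C; then 11, -80 to -30 °C; then MeI, DMPU, -30 to 0 °C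
Reagents that add atoms: iodomethane, CI
Why: Enolate 12 adds with its terminal carbon (C9) to the acylsilane carbonyl (C8), the tert-butyldimethylsilyl group migrates from carbon to oxygen (Brook rearrangement) and the silyl-stabilised allyl anion closes on C10 to the cis-1,2-divinylcyclopropanolate 13, whose anionic oxy-Cope rearrangement forms C5–C6, breaks C8–C10 and leaves the regiodefined C10 enolate 14, which is C-methylated at C1. The closest known reaction type is the Brook-rearrangement-mediated (3+4) annulation of β-silylacryloylsilanes with lithium enolates of alkenyl methyl ketones, followed by an ordinary enolate alkylation. The seven-membered ring closes by a [3,3]-sigmatropic shift through a boat transition state, after a 3-exo-trig closure of the cyclopropane. C5 and C6 are set by the suprafacial shift, which turns the Z geometry of 11 into the cis relation of H5 and the silyl group, and by the α-silyloxy group at C2, which keeps the stacked allyl unit on the β face of the cyclopentene; the same group should send iodomethane to the β face of C1 (trans ring fusion). The step needs 1,2-addition to the acylsilane, which its highly electrophilic carbonyl group secures; deprotonation only at the acetyl methyl group, which the C4 ketal (no γ-hydrogen) secures; and C- before O-alkylation, which the tetrasubstituted lithium enolate in THF/DMPU favours.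

Step 10
Reactants: 15 2α,8-bis(tert-butyldimethylsilyloxy)-6α-(dimethylphenylsilyl)-4,4-ethylenedioxy-1β-methylbicyclo[5.3.0]dec-7-en-10-one
Product: 16 6α-(dimethylphenylsilyl)-4,4-ethylenedioxy-2α-hydroxy-1β-methylbicyclo[5.3.0]decane-8,10-dione
Conditions: TBAF, AcOH, THF, 0 to 40 °C
Reagents that add atoms: none
Why: Fluoride cleaves the silyl enol ether (the 8,10-dione buffers itself as its enolate and so resists retro-aldol cleavage) and the C2 silyl ether, while the ketal and the C6–Si bond are stable.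

Step 11
Reactants: 16 6α-(dimethylphenylsilyl)-4,4-ethylenedioxy-2α-hydroxy-1β-methylbicyclo[5.3.0]decane-8,10-dione
Product: 17 6α-(dimethylphenylsilyl)-4,4-ethylenedioxy-2α-hydroxy-1β-methyl-10-oxobicyclo[5.3.0]dec-8-en-8-yl trifluoromethanesulfonate
Conditions: PhNTf2, Et3N, DMAP (cat.), CH2Cl2, 0 °C to rt
Reagents that add atoms: N-phenylbis(trifluoromethanesulfonimide), O=S(=O)(N(c1ccccc1)S(=O)(=O)C(F)(F)F)C(F)(F)F
Why: O-Sulfonylation of the 1,3-diketone enolate at the less hindered oxygen (on C8, remote from quaternary C1) should give the vinylogous acyl triflate with C8=C9 conjugated to C10=O; the neutral C2 hydroxyl does not react with this reagent.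

Step 12
Reactants: 17 6α-(dimethylphenylsilyl)-4,4-ethylenedioxy-2α-hydroxy-1β-methyl-10-oxobicyclo[5.3.0]dec-8-en-8-yl trifluoromethanesulfonate
Product: 18 6α-(dimethylphenylsilyl)-4,4-ethylenedioxy-2α-hydroxy-1β,8-dimethylbicyclo[5.3.0]dec-8-en-10-one
Conditions: Me2CuLi (from CuI and MeLi, 3 equiv), Et2O/THF, -78 to -30 °C
Reagents that add atoms: lithium dimethylcuprate, [Li+].C[Cu-]C
Why: Conjugate addition–elimination of the cuprate at the β-carbon of the β-triflyloxy enone installs the C8 methyl group with the double bond at C8=C9.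

Step 13
Reactants: 18 6α-(dimethylphenylsilyl)-4,4-ethylenedioxy-2α-hydroxy-1β,8-dimethylbicyclo[5.3.0]dec-8-en-10-one
Product: 19 6α-(dimethylphenylsilyl)-4,4-ethylenedioxy-1β,8-dimethylbicyclo[5.3.0]dec-8-ene-2,10-dione
Conditions: Dess–Martin periodinane, NaHCO3, CH2Cl2, rt
Reagents that add atoms: none
Why: Dess–Martin oxidation of the only hydroxyl group; the directing C2 stereocentre has done its work and is erased.

Step 14
Reactants: 19 6α-(dimethylphenylsilyl)-4,4-ethylenedioxy-1β,8-dimethylbicyclo[5.3.0]dec-8-ene-2,10-dione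
Product: 21 6α-(dimethylphenylsilyl)-2β-hydroxy-1β,8-dimethylbicyclo[5.3.0]dec-8-ene-4,10-dione, via 2β-alcohol ketal 20 (not isolated)
Conditions: NaBH4, MeOH/CH2Cl2, -40 °C; acetone quench; then PPTS, acetone/H2O, 40 °C
Reagents that add atoms: water, O
Why: Hydride should attack the C2 cyclopentanone from the α face, anti to the β-methyl group on the adjacent quaternary C1 (as in 17-oxo steroids), giving the 2β-alcohol faster than the hindered conjugated C10 ketone reacts; buffered hydrolysis then unmasks the C4 ketone under conditions mild enough to spare the β-hydroxy ketone.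

Step 15
Reactants: 21 6α-(dimethylphenylsilyl)-2β-hydroxy-1β,8-dimethylbicyclo[5.3.0]dec-8-ene-4,10-dione
Product: 22 6α-(dimethylphenylsilyl)-2β,4β-dihydroxy-4α-isopropyl-1β,8-dimethylbicyclo[5.3.0]dec-8-en-10-one
Conditions: i-PrMgCl, anhydrous CeCl3, THF, -78 °C
Reagents that add atoms: isopropylmagnesium chloride, CC(C)[Mg]Cl
Why: Organocerium 1,2-addition to the cyclopentanone, which should be faster than addition to the neopentyl conjugated C10 ketone; the reagent enters from the α face, anti to the C5–C6 bond and to the β substituents at C1 and C2, so the new hydroxyl is β.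

Step 16
Reactants: 22 6α-(dimethylphenylsilyl)-2β,4β-dihydroxy-4α-isopropyl-1β,8-dimethylbicyclo[5.3.0]dec-8-en-10-one
Product: 23 2β,4β,6α-trihydroxy-4α-isopropyl-1β,8-dimethylbicyclo[5.3.0]dec-8-en-10-one
Conditions: KBr, AcOOH, NaOAc, AcOH, rt
Reagents that add atoms: peracetic acid, CC(=O)OO
Why: Fleming–Tamao oxidation (ipso-bromodesilylation of the phenyl group, then peracid-induced shift of C6 from silicon to oxygen with retention) gives the 6α-alcohol; the electron-poor enone double bond is not epoxidised.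

Step 17
Reactants: 23 2β,4β,6α-trihydroxy-4α-isopropyl-1β,8-dimethylbicyclo[5.3.0]dec-8-en-10-one
Product: 24 2β-acetoxy-4α-isopropyl-1β,8-dimethylbicyclo[5.3.0]dec-8-ene-4β,6α,10α-triol
Conditions: acetaldehyde (excess), SmI2 (0.3 equiv), THF, -10 °C
Reagents that add atoms: acetaldehyde, CC=O
Why: Evans–Tishchenko reduction, in which the 2β-hydroxyl forms a hemiacetal with acetaldehyde and delivers its hydride within the samarium chelate to the β face of the C10 ketone, so C10–OH forms α (1,3-anti) and the C2 oxygen emerges as the acetate in the same step; C4–OH and C6–OH have no carbonyl group within reach.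

Step 18
Reactants: 24 2β-acetoxy-4α-isopropyl-1β,8-dimethylbicyclo[5.3.0]dec-8-ene-4β,6α,10α-triol
Product: 26 2β-acetoxy-8β,9α-epoxy-4α-isopropyl-1β,8α-dimethylbicyclo[5.3.0]decane-4β,6α,10α-triol, via E cycloheptene 25 (not isolated)
Conditions: hν (254 nm, quartz), methyl benzoate, Et2O/pentane, -78 °C; then mCPBA, NaHCO3, -78 °C, dark; cycle repeated
Reagents that add atoms: 3-chloroperbenzoic acid, O=C(OO)c1cccc(Cl)c1
Why: Proposed new method: singlet-sensitised Z to E photoisomerisation of the trisubstituted cycloheptene at -78 °C gives the strained E isomer 25, whose twisted double bond should take up oxygen from the peracid on its only exposed face far faster than the Z alkene, and a concerted syn oxygen transfer to an E cycloalkene must give the trans-fused oxirane; the twist sense that keeps the C8 methyl group away from the β-axial C1 methyl group leads to the 8β,9α-oxirane; the closest known reaction types are the aromatic-ester-sensitised generation of trans-cycloheptene at low temperature with trapping by electrophiles in the dark and the stereospecific peracid epoxidation of trans-cyclooctene.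

Step 19
Reactants: 26 2β-acetoxy-8β,9α-epoxy-4α-isopropyl-1β,8α-dimethylbicyclo[5.3.0]decane-4β,6α,10α-triol
Product: 27 2β-acetoxy-8β,9α-epoxy-4β,10α-dihydroxy-4α-isopropyl-1β,8α-dimethylbicyclo[5.3.0]dec-6α-yl 3,4-dimethoxybenzoate (CNP0197096.4)
Conditions: 3,4-dimethoxybenzoyl chloride (1.1 equiv), pyridine, DMAP (cat.), CH2Cl2, -20 to 0 °C
Reagents that add atoms: 3,4-dimethoxybenzoyl chloride, COc1ccc(C(Cl)=O)cc1OC
Why: DMAP-catalysed acylation of the least hindered hydroxyl group, since C10–OH lies between quaternary C1 and the oxirane and C4–OH is tertiary; the mild non-acidic conditions should spare the strained oxirane.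

Compound list
1 | cyclopent-4-ene-1,3-dione | O=C1CC(=O)C=C1 | starting material
2 | 1,4-dioxaspiro[4.4]non-8-en-7-one | O=C1CC2(OCCO2)C=C1 | intermediate
3 | 8-iodo-1,4-dioxaspiro[4.4]non-8-en-7-one | O=C1CC2(OCCO2)C=C1I | intermediate
4 | (7R)-8-iodo-1,4-dioxaspiro[4.4]non-8-en-7-ol | O[C@@H]1CC2(OCCO2)C=C1I | intermediate
5 | tert-butyl{[(7R)-8-iodo-1,4-dioxaspiro[4.4]non-8-en-7-yl]oxy}dimethylsilane | CC(C)(C)[Si](C)(C)O[C@@H]1CC2(OCCO2)C=C1I | intermediate
6 | 1-[(7R)-7-(tert-butyldimethylsilyloxy)-1,4-dioxaspiro[4.4]non-8-en-8-yl]ethan-1-one | CC(=O)C1=CC2(OCCO2)C[C@H]1O[Si](C)(C)C(C)(C)C | intermediate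
7 | tert-butyldimethyl(prop-2-yn-1-yloxy)silane | C#CCO[Si](C)(C)C(C)(C)C | starting material
8 | tert-butyl{[3-(dimethylphenylsilyl)prop-2-yn-1-yl]oxy}dimethylsilane | C[Si](C)(c1ccccc1)C#CCO[Si](C)(C)C(C)(C)C | intermediate (not isolated)
9 | 1-(tert-butyldimethylsilyl)-3-(dimethylphenylsilyl)prop-2-yn-1-ol (racemic) | C[Si](C)(c1ccccc1)C#CC(O)[Si](C)(C)C(C)(C)C | intermediate
10 | (2Z)-1-(tert-butyldimethylsilyl)-3-(dimethylphenylsilyl)prop-2-en-1-ol (racemic) | C[Si](C)(c1ccccc1)/C=C\C(O)[Si](C)(C)C(C)(C)C | intermediate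
11 | (2Z)-1-(tert-butyldimethylsilyl)-3-(dimethylphenylsilyl)prop-2-en-1-one | C[Si](C)(c1ccccc1)/C=C\C(=O)[Si](C)(C)C(C)(C)C | intermediate
12 | lithium enolate of 6 at the acetyl methyl group (2-oxido diene) | C=C(O[Li])C1=CC2(OCCO2)C[C@H]1O[Si](C)(C)C(C)(C)C | intermediate (not isolated)
13 | lithium cis-1,2-divinylcyclopropanolate: cyclopropane of C8 (silyloxy, Z-2-silylvinyl), C9 (CH2) and C10 (oxido, cyclopentenyl), the two alkenyl groups cis and on the face of the cyclopentene opposite to its silyloxy group | [Li]O[C@@]3(C[C@@]3(O[Si](C)(C)C(C)(C)C)/C=C\[Si](C)(C)c4ccccc4)C1=CC2(OCCO2)C[C@H]1O[Si](C)(C)C(C)(C)C | intermediate (not isolated)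
14 | lithium C10(O)=C1 enolate of the annulated bicycle (5α-H, 6α-silyl, 2α-silyloxy, C7=C8 silyl enol ether, C4 ketal) | C[Si](C)(c1ccccc1)[C@@H]2C=C(O[Si](C)(C)C(C)(C)C)CC(O[Li])=C3[C@H](O[Si](C)(C)C(C)(C)C)CC4(OCCO4)[C@@H]23 | intermediate (not isolated)
15 | 2α,8-bis(tert-butyldimethylsilyloxy)-6α-(dimethylphenylsilyl)-4,4-ethylenedioxy-1β-methyl-5α-H-bicyclo[5.3.0]dec-7-en-10-one | C[Si](C)(c1ccccc1)[C@@H]2C=C(O[Si](C)(C)C(C)(C)C)CC(=O)[C@]3(C)[C@H](O[Si](C)(C)C(C)(C)C)CC4(OCCO4)[C@@H]23 | intermediate
16 | 6α-(dimethylphenylsilyl)-4,4-ethylenedioxy-2α-hydroxy-1β-methyl-5α-H-bicyclo[5.3.0]decane-8,10-dione | C[Si](C)(c1ccccc1)[C@@H]2CC(=O)CC(=O)[C@]3(C)[C@H](O)CC4(OCCO4)[C@@H]23 | intermediate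
17 | 6α-(dimethylphenylsilyl)-4,4-ethylenedioxy-2α-hydroxy-1β-methyl-10-oxo-5α-H-bicyclo[5.3.0]dec-8-en-8-yl trifluoromethanesulfonate | C[Si](C)(c1ccccc1)[C@@H]2CC(OS(=O)(=O)C(F)(F)F)=CC(=O)[C@]3(C)[C@H](O)CC4(OCCO4)[C@@H]23 | intermediate
18 | 6α-(dimethylphenylsilyl)-4,4-ethylenedioxy-2α-hydroxy-1β,8-dimethyl-5α-H-bicyclo[5.3.0]dec-8-en-10-one | C[Si](C)(c1ccccc1)[C@@H]2CC(C)=CC(=O)[C@]3(C)[C@H](O)CC4(OCCO4)[C@@H]23 | intermediate
19 | 6α-(dimethylphenylsilyl)-4,4-ethylenedioxy-1β,8-dimethyl-5α-H-bicyclo[5.3.0]dec-8-ene-2,10-dione | C[Si](C)(c1ccccc1)[C@@H]2CC(C)=CC(=O)[C@]3(C)C(=O)CC4(OCCO4)[C@@H]23 | intermediate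
20 | 6α-(dimethylphenylsilyl)-4,4-ethylenedioxy-2β-hydroxy-1β,8-dimethyl-5α-H-bicyclo[5.3.0]dec-8-en-10-one | C[Si](C)(c1ccccc1)[C@@H]2CC(C)=CC(=O)[C@]3(C)[C@@H](O)CC4(OCCO4)[C@@H]23 | intermediate (not isolated)
21 | 6α-(dimethylphenylsilyl)-2β-hydroxy-1β,8-dimethyl-5α-H-bicyclo[5.3.0]dec-8-ene-4,10-dione | C[Si](C)(c1ccccc1)[C@@H]2CC(C)=CC(=O)[C@]3(C)[C@@H](O)CC(=O)[C@@H]23 | intermediate
22 | 6α-(dimethylphenylsilyl)-2β,4β-dihydroxy-4α-isopropyl-1β,8-dimethyl-5α-H-bicyclo[5.3.0]dec-8-en-10-one | C[Si](C)(c1ccccc1)[C@@H]2CC(C)=CC(=O)[C@]3(C)[C@@H](O)C[C@](O)(C(C)C)[C@@H]23 | intermediate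
23 | 2β,4β,6α-trihydroxy-4α-isopropyl-1β,8-dimethyl-5α-H-bicyclo[5.3.0]dec-8-en-10-one | O[C@@H]2CC(C)=CC(=O)[C@]3(C)[C@@H](O)C[C@](O)(C(C)C)[C@@H]23 | intermediate
24 | 2β-acetoxy-4α-isopropyl-1β,8-dimethyl-5α-H-bicyclo[5.3.0]dec-8-ene-4β,6α,10α-triol (Z ring alkene) | O[C@@H]2CC(C)=C[C@H](O)[C@]3(C)[C@@H](OC(C)=O)C[C@](O)(C(C)C)[C@@H]23 | intermediate
25 | (8E) isomer of 24, with C7 and C10 trans on the ring double bond | O[C@@H]2C/C(C)=C/[C@H](O)[C@]3(C)[C@@H](OC(C)=O)C[C@](O)(C(C)C)[C@@H]23 | intermediate (not isolated)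
26 | 2β-acetoxy-8β,9α-epoxy-4α-isopropyl-1β,8α-dimethyl-5α-H-bicyclo[5.3.0]decane-4β,6α,10α-triol (oxirane trans-fused) | O[C@@H]2C[C@@]3(C)O[C@@H]3[C@H](O)[C@]3(C)[C@@H](OC(C)=O)C[C@](O)(C(C)C)[C@@H]23 | intermediate
27 | 2β-acetoxy-8β,9α-epoxy-4β,10α-dihydroxy-4α-isopropyl-1β,8α-dimethyl-5α-H-bicyclo[5.3.0]dec-6α-yl 3,4-dimethoxybenzoate (CNP0197096.4) | COc1ccc(C(=O)O[C@@H]2C[C@@]3(C)O[C@@H]3[C@H](O)[C@]3(C)[C@@H](OC(C)=O)C[C@](O)(C(C)C)[C@@H]23)cc1OC | target

Total step count: 19. Longest linear sequence: 16 steps (steps 1 to 5 and 9 to 19); steps 6 to 8 make the second fragment.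

Steps most likely to fail

Step 18. The stationary share of the E isomer may stay too low, the E isomer may revert before it is trapped, the other twist sense may form, or slow background epoxidation of the Z alkene may give the cis-fused oxirane. The fallback sets out from 24 and comes back at 26, and each of its operations has direct precedent on trans-cycloheptene or trans-cyclooctene. A solution of 24 and methyl benzoate is circulated through a 254 nm flow photoreactor and then through a cooled bed of AgNO3 on silica gel, which binds only the strained E isomer and so drains the photoequilibrium. The bound material, the silver nitrate complex of the E cycloheptene F1, is then taken up cold and decomplexed at -78 °C with aqueous NaCl in the presence of mCPBA, so that the liberated E alkene is epoxidised stereospecifically to 26.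

Step 9. The β-silyloxy enolate 14 may lose silanolate before it is methylated, methylation may occur on oxygen, or the approach to C5 and C1 may be unselective. The fallback sets out from 6 and comes back at 16. The silyl ether of 6 is removed with HF·pyridine to give the hydroxy ketone 1-[(7R)-7-hydroxy-1,4-dioxaspiro[4.4]non-8-en-8-yl]ethan-1-one F2. Two equivalents of LDA turn it into the alkoxide enolate, whose oxido group cannot leave and still shields the α face. Annulation with 11 and methylation with one equivalent of MeI then give the 2α-hydroxy silyl enol ether F3, and TBAF converts it into 16.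

Step 17. The trans relation of the C2 oxygen and C10 on the cyclopentane may keep the hemiacetal hydride from reaching the carbonyl carbon, or retro-aldol cleavage of C1–C2 may intervene. The fallback sets out from 22 and comes back at 24. The C2 hydroxyl of 22, the only secondary one, is acetylated with Ac2O, pyridine and DMAP to the acetate F4. Fleming–Tamao oxidation (KBr, AcOOH, NaOAc, AcOH) gives the 6α-hydroxy enone F5. Reagent-controlled Corey–Bakshi–Shibata reduction with stoichiometric (R)-2-methyl-CBS-oxazaborolidine and BH3·SMe2 (quaternary C1 as the large group) should then deliver hydride to the β face of C10 and give 24.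

Further compounds
F1 | step 18 | silver nitrate complex of the (8E) isomer of 24 | O[C@@H]2C/C(C)=C/[C@H](O)[C@]3(C)[C@@H](OC(C)=O)C[C@](O)(C(C)C)[C@@H]23.[Ag+].[O-][N+](=O)[O-]
F2 | step 9 | 1-[(7R)-7-hydroxy-1,4-dioxaspiro[4.4]non-8-en-8-yl]ethan-1-one | CC(=O)C1=CC2(OCCO2)C[C@H]1O
F3 | step 9 | 8-(tert-butyldimethylsilyloxy)-6α-(dimethylphenylsilyl)-4,4-ethylenedioxy-2α-hydroxy-1β-methyl-5α-H-bicyclo[5.3.0]dec-7-en-10-one | C[Si](C)(c1ccccc1)[C@@H]2C=C(O[Si](C)(C)C(C)(C)C)CC(=O)[C@]3(C)[C@H](O)CC4(OCCO4)[C@@H]23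
F4 | step 17 | 2β-acetoxy-6α-(dimethylphenylsilyl)-4β-hydroxy-4α-isopropyl-1β,8-dimethyl-5α-H-bicyclo[5.3.0]dec-8-en-10-one | C[Si](C)(c1ccccc1)[C@@H]2CC(C)=CC(=O)[C@]3(C)[C@@H](OC(C)=O)C[C@](O)(C(C)C)[C@@H]23
F5 | step 17 | 2β-acetoxy-4β,6α-dihydroxy-4α-isopropyl-1β,8-dimethyl-5α-H-bicyclo[5.3.0]dec-8-en-10-one | O[C@@H]2CC(C)=CC(=O)[C@]3(C)[C@@H](OC(C)=O)C[C@](O)(C(C)C)[C@@H]23
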